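**Retrosynthetic overview**

1. Target ⇐ tetra-O-silyl trans-3,4-diarylchroman ⇐ diol (Mitsunobu closure at O1–C2) ⇐ trans-3,4-diarylchroman-2-one; C2 is carried at the acid oxidation level so that O1–C2 can act as the tether of the key step.
2. Key disconnection C3–C4: the lactone (ring C) ⇐ aryl α-diazo(aryl)acetate of a 2-benzylphenol by stereoselective rhodium-carbene 1,6 C–H insertion. Enabling feature: C4 is a CH2 between ring A (C7–O para to C4a) and ring F (O para, OMe ortho to its attachment carbon), so its C–H is the most hydridic one within reach; O1 on C8a, ortho to C4a, holds the ring B carbene carbon C3 six atoms from C4–H.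
3. Diarylmethane ⇐ ring F aryllithium (5'-bromo-(R)-isoflavan) + 2-hydroxy-4-silyloxybenzaldehyde (ring A), then ionic deoxygenation; ring B enters as a 2-silyloxy-4,5-dimethoxyphenylacetic acid.
4. Lower (R)-isoflavan ⇐ Pd α-arylation of 7-silyloxychroman-4-one, Ru transfer hydrogenation with dynamic kinetic resolution (sets the lower stereocentre), hydrogenolysis, bromination para to the ring F phenol.
5. Ring order: rings D/E are bought as the chromanone; rings A, B and F are aromatic building blocks; ring C is closed last, first as the lactone at C3–C4 (both upper stereocentres), then re-closed as the pyran at O1–C2.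

Key step: step 15

**Remarks**

- TIPS = triisopropylsilyl. ArF = 2-methoxy-4-(TIPS-oxy)-5-[(3R)-7-(TIPS-oxy)chroman-3-yl]phenyl.
- Upper unit: O1, C2, C3, C4, C4a–C8a; ring A (benzo), ring C (pyran), ring B (aryl on C3).
- Lower isoflavan: ring D (benzo), ring E (pyran), ring F (its 3-aryl group, which is also the aryl on upper C4). In the free lower fragment ring F is numbered C1' (on the chroman), C2' (oxygen), C4' (OMe), C5' (later link).
- Rh2(S-PTAD)4 = dirhodium tetrakis[(S)-(1-adamantyl)(N-phthalimido)acetate].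
- Assumption: the sense of induction of Rh2(S-PTAD)4 in the six-membered insertion of step 15 is taken to give the (4S) centre; the mirror-image catalyst Rh2(R-PTAD)4 would be used if the other hydrogen is selected.

**Route**

Step 1
Reactants: 1 7-hydroxychroman-4-one
Product: 2 7-(TIPS-oxy)chroman-4-one
Conditions: TIPSCl, imidazole, DMF, rt
Reagents that add atoms: triisopropylsilyl chloride, CC(C)[Si](Cl)(C(C)C)C(C)C
Why: Silylation of the only hydroxyl group (a phenol) gives a bulky aryl silyl ether that should survive the later basic, reductive and acidic steps and that later shields the open positions of ring D.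

Step 2
Reactants: 3 2-bromo-5-methoxyphenol
Product: 4 2-(benzyloxy)-1-bromo-4-methoxybenzene
Conditions: BnBr, K2CO3, DMF, 50 °C
Reagents that add atoms: benzyl bromide, BrCc1ccccc1
Why: Williamson etherification of the phenol; benzyl is chosen because step 5 removes it in the same operation as the benzylic hydroxyl group.

Step 3
Reactants: 2 7-(TIPS-oxy)chroman-4-one; 4 2-(benzyloxy)-1-bromo-4-methoxybenzene
Product: 5 rac-3-[2-(benzyloxy)-4-methoxyphenyl]-7-(TIPS-oxy)chroman-4-one
Conditions: Pd(OAc)2 (5 mol%), XPhos (10 mol%), K3PO4, toluene, 100 °C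
Reagents that add atoms: none
Why: Palladium-catalysed α-arylation of the ketone (Buchwald–Hartwig-type enolate arylation, known for chroman-4-ones): oxidative addition of zerovalent palladium into the C–Br bond, enolate binding and reductive elimination should give the racemic isoflavanone, whose enolisable C3 is exploited in step 4.

Step 4
Reactants: 5 rac-3-[2-(benzyloxy)-4-methoxyphenyl]-7-(TIPS-oxy)chroman-4-one
Product: 6 (3R,4R)-3-[2-(benzyloxy)-4-methoxyphenyl]-7-(TIPS-oxy)chroman-4-ol (cis)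
Conditions: RuCl[(R,R)-TsDPEN](p-cymene) (2 mol%), HCO2H/Et3N (5:2), EtOAc, 40 °C
Reagents that add atoms: none
Why: Noyori–Ikariya asymmetric transfer hydrogenation with dynamic kinetic resolution: C3 racemises through the enol under Et3N while the (R,R) catalyst reduces only the ketone enantiomer whose aryl group lies anti to the incoming hydride, so the cis-(3R,4R) alcohol should form and the single stereocentre of the lower unit is set (sense by analogy with chroman-4-one, which gives the (S) alcohol with the (S,S) catalyst).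

Step 5
Reactants: 6 (3R,4R)-3-[2-(benzyloxy)-4-methoxyphenyl]-7-(TIPS-oxy)chroman-4-ol
Product: 7 5-methoxy-2-[(3R)-7-(TIPS-oxy)chroman-3-yl]phenol
Conditions: H2 (1 atm), 10% Pd/C, EtOH/AcOH (10:1), rt
Reagents that add atoms: none
Why: Hydrogenolysis over Pd/C should cleave both the benzyl ether and the benzylic C4–OH bond (activated by the para silyloxy group) without touching C3, and it unveils the ring F phenol that directs step 6.

Step 6
Reactants: 7 5-methoxy-2-[(3R)-7-(TIPS-oxy)chroman-3-yl]phenol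
Product: 8 4-bromo-5-methoxy-2-[(3R)-7-(TIPS-oxy)chroman-3-yl]phenol
Conditions: NBS (1.0 equiv), MeCN, −30 → 0 °C
Reagents that add atoms: N-bromosuccinimide, O=C1CCC(=O)N1Br
Why: Electrophilic aromatic bromination should go to C5' of ring F, para to the free phenol and ortho to OMe, which is the most activated and an unhindered site, whereas C3' lies between two oxygens and the open positions of ring D are less activated and flanked by the bulky TIPS ether.

Step 7
Reactants: 8 4-bromo-5-methoxy-2-[(3R)-7-(TIPS-oxy)chroman-3-yl]phenol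
Product: 9 (3R)-3-[5-bromo-4-methoxy-2-(TIPS-oxy)phenyl]-7-(TIPS-oxy)chromane
Conditions: TIPSOTf, 2,6-lutidine, CH2Cl2, 0 °C → rt
Reagents that add atoms: triisopropylsilyl triflate, CC(C)[Si](OS(=O)(=O)C(F)(F)F)(C(C)C)C(C)C
Why: Silylation of the hindered phenol with the silyl triflate completes a protecting-group pattern of silyl ethers only, which tolerates the aryllithium of step 11 and the carbene of step 15 and allows one final deprotection.

Step 8
Reactants: 10 2,4-dihydroxybenzaldehyde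
Product: 11 2-hydroxy-4-(TIPS-oxy)benzaldehyde
Conditions: TIPSCl (1.05 equiv), imidazole, CH2Cl2, 0 °C
Reagents that add atoms: triisopropylsilyl chloride, CC(C)[Si](Cl)(C(C)C)C(C)C
Why: The 4-hydroxyl group is silylated selectively because the 2-hydroxyl group is held in a hydrogen bond to the aldehyde and is less nucleophilic.

Step 9
Reactants: 12 2-(2-bromo-4,5-dimethoxyphenyl)acetic acid
Product: 13 2-(2-hydroxy-4,5-dimethoxyphenyl)acetic acid
Conditions: CuI (10 mol%), 1,10-phenanthroline (20 mol%), KOH, DMSO/H2O (1:1), 100 °C, argon; then 1 M HCl, 0 °C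
Reagents that add atoms: potassium hydroxide, [K+].[OH-]
Why: Copper-catalysed hydroxylation of the aryl bromide (Ullmann-type C–O coupling with hydroxide), assisted by the neighbouring carboxylate, should give the hydroxy acid, which is isolated cold and used at once to avoid lactonisation.

Step 10
Reactants: 13 2-(2-hydroxy-4,5-dimethoxyphenyl)acetic acid
Product: 15 2-[4,5-dimethoxy-2-(TIPS-oxy)phenyl]acetic acid, via disodium salt of the hydroxy acid 14 (not isolated)
Conditions: NaH (2.1 equiv), THF, 0 °C; TIPSCl (1.1 equiv), 0 °C → rt; cold 1 M HCl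
Reagents that add atoms: triisopropylsilyl chloride, CC(C)[Si](Cl)(C(C)C)C(C)C
Why: In the dianion the phenoxide is far more nucleophilic than the carboxylate and should be silylated selectively, any silyl ester being hydrolysed in the acidic work-up; silicon on this oxygen leaves no C–H next to the later carbene.

Step 11
Reactants: 9 (3R)-3-[5-bromo-4-methoxy-2-(TIPS-oxy)phenyl]-7-(TIPS-oxy)chromane; 11 2-hydroxy-4-(TIPS-oxy)benzaldehyde
Product: 18 2-[ArF(hydroxy)methyl]-5-(TIPS-oxy)phenol (both carbinol epimers), via aryllithium ArF–Li 16 (not isolated), via sodium 2-formyl-5-(TIPS-oxy)phenoxide 17 (not isolated)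
Conditions: 9, n-BuLi, THF, −78 °C; 11, NaH (1.0 equiv), THF, 0 °C; combined at −78 → −20 °C; aq. NH4Cl
Reagents that add atoms: none
Why: Bromine–lithium exchange gives an aryllithium stabilised by its ortho methoxy group, which adds to the aldehyde (1,2-addition) of the phenoxide made beforehand with NaH so that no aryllithium is lost to the acidic OH; the carbinol centre forms as a mixture and is removed in step 12.

Step 12
Reactants: 18 2-[ArF(hydroxy)methyl]-5-(TIPS-oxy)phenol
Product: 19 2-(ArF-methyl)-5-(TIPS-oxy)phenol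
Conditions: Et3SiH, TFA, CH2Cl2, −40 → 0 °C
Reagents that add atoms: none
Why: Ionic hydrogenation: acid ionises the carbinol to a cation stabilised by the para oxygens of both rings (quinone methide type), which Et3SiH should capture to give the diarylmethane whose CH2 is the site of the key step.

Step 13
Reactants: 19 2-(ArF-methyl)-5-(TIPS-oxy)phenol; 15 2-[4,5-dimethoxy-2-(TIPS-oxy)phenyl]acetic acid
Product: 20 2-(ArF-methyl)-5-(TIPS-oxy)phenyl 2-[4,5-dimethoxy-2-(TIPS-oxy)phenyl]acetate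
Conditions: DCC, DMAP (cat.), CH2Cl2, 0 °C → rt
Reagents that add atoms: none
Why: Steglich esterification of the only free hydroxyl group installs the O1–C2 bond at the acid oxidation level as the tether for the key step.

Step 14
Reactants: 20 2-(ArF-methyl)-5-(TIPS-oxy)phenyl 2-[4,5-dimethoxy-2-(TIPS-oxy)phenyl]acetate
Product: 21 2-(ArF-methyl)-5-(TIPS-oxy)phenyl 2-diazo-2-[4,5-dimethoxy-2-(TIPS-oxy)phenyl]acetate
Conditions: p-ABSA, DBU, MeCN, 0 °C → rt
Reagents that add atoms: 4-acetamidobenzenesulfonyl azide, CC(=O)Nc1ccc(cc1)S(=O)(=O)N=[N+]=[N-]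
Why: Regitz diazo transfer to the activated methylene group of the aryl arylacetate should give the donor/acceptor diazo ester.

Step 15
Reactants: 21 2-(ArF-methyl)-5-(TIPS-oxy)phenyl 2-diazo-2-[4,5-dimethoxy-2-(TIPS-oxy)phenyl]acetate
Product: 23 (3R,4S)-4-ArF-3-[4,5-dimethoxy-2-(TIPS-oxy)phenyl]-7-(TIPS-oxy)chroman-2-one (trans lactone), via C3-epimeric lactone mixture 22 (not isolated)
Conditions: Rh2(S-PTAD)4 (1 mol%), CH2Cl2, −20 °C → rt, 21 added over 4 h (final 0.01 M); then DBU (0.3 equiv), rt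
Reagents that add atoms: none
Why: Proposed new method: loss of N2 at the dirhodium tetracarboxylate gives a donor/acceptor rhodium carbene at C3 which, from the s-cis rotamer of the aryl ester, takes up hydride from and bonds to the doubly benzylic C4 in one asynchronous three-centre event (1,6 C–H insertion through a six-membered transition state), the C4–H bond being made hydridic by the para oxygens of ring A and ring F. The closest known reactions are the enantioselective intramolecular 1,5 C–H insertion of aryldiazoacetates into benzylic ether C–H bonds (2,3-dihydrobenzofuran synthesis with chiral dirhodium carboxylates) and the intermolecular insertion of aryldiazoacetates into benzylic methylene groups; the new element is the six-membered closure onto a diarylmethane through an aryl ester tether. Ring C is closed as its six-membered lactone by this C3–C4 bond. C4 is set by the chiral carboxylate pocket, which distinguishes the two diastereotopic hydrogens of the CH2 group, and C3, which is enolisable, is then equilibrated by DBU to the trans arrangement with both aryl groups pseudo-equatorial, so that the catalyst-set centre is relayed to the second one. The step needs site selectivity for C4–H over attack on C8 of ring A, insertion next to an ether oxygen and carbene dimerisation; this is secured by the absence of any sp3 C–H five atoms from the carbene, by silicon instead of carbon on the ortho oxygen of ring B, by the bulky 7-O-TIPS group next to C8, and by slow addition at high dilution.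

Step 16
Reactants: 23 (3R,4S)-4-ArF-3-[4,5-dimethoxy-2-(TIPS-oxy)phenyl]-7-(TIPS-oxy)chroman-2-one
Product: 24 (2R,3S)-3-ArF-2-[4,5-dimethoxy-2-(TIPS-oxy)phenyl]-3-[2-hydroxy-4-(TIPS-oxy)phenyl]propan-1-ol
Conditions: LiBH4, THF, 0 °C → rt; aq. NH4Cl
Reagents that add atoms: none
Why: Hydride reduction of the reactive aryl lactone should give the primary alcohol and free the ring A phenol while the silyl ethers stay intact, and C3 is no longer enolisable once C2 is reduced.

Step 17
Reactants: 24 (2R,3S)-3-ArF-2-[4,5-dimethoxy-2-(TIPS-oxy)phenyl]-3-[2-hydroxy-4-(TIPS-oxy)phenyl]propan-1-ol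
Product: 25 (3R,4S)-4-ArF-3-[4,5-dimethoxy-2-(TIPS-oxy)phenyl]-7-(TIPS-oxy)chromane
Conditions: PPh3, DIAD, THF, 0 °C → rt
Reagents that add atoms: none
Why: Intramolecular Mitsunobu etherification (6-exo-tet displacement of the activated primary alcohol by the only free phenol) should re-close ring C at O1–C2 without touching a stereocentre.

Step 18
Reactants: 25 (3R,4S)-4-ArF-3-[4,5-dimethoxy-2-(TIPS-oxy)phenyl]-7-(TIPS-oxy)chromane
Product: 26 (3R,4S)-4-{4-hydroxy-5-[(3R)-7-hydroxychroman-3-yl]-2-methoxyphenyl}-3-(2-hydroxy-4,5-dimethoxyphenyl)chroman-7-ol (target)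
Conditions: TBAF, AcOH, THF, 0 °C → rt, argon
Reagents that add atoms: none
Why: Fluoride should cleave the four aryl silyl ethers in one operation, with acetic acid buffering the phenoxides and exclusion of air protecting the electron-rich tetraphenol.

**Compound list**

1 | 7-hydroxychroman-4-one | O=C1CCOc2cc(O)ccc21 | starting material
2 | 7-(TIPS-oxy)chroman-4-one | O=C1CCOc2cc(O[Si](C(C)C)(C(C)C)C(C)C)ccc21 | intermediate
3 | 2-bromo-5-methoxyphenol | COc1ccc(Br)c(O)c1 | starting material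
4 | 2-(benzyloxy)-1-bromo-4-methoxybenzene | COc1ccc(Br)c(OCc2ccccc2)c1 | intermediate
5 | rac-3-[2-(benzyloxy)-4-methoxyphenyl]-7-(TIPS-oxy)chroman-4-one | COc1ccc(C2COc3cc(O[Si](C(C)C)(C(C)C)C(C)C)ccc3C2=O)c(OCc2ccccc2)c1 | intermediate
6 | (3R,4R)-3-[2-(benzyloxy)-4-methoxyphenyl]-7-(TIPS-oxy)chroman-4-ol (cis) | COc1ccc([C@@H]2COc3cc(O[Si](C(C)C)(C(C)C)C(C)C)ccc3[C@@H]2O)c(OCc2ccccc2)c1 | intermediate
7 | 5-methoxy-2-[(3R)-7-(TIPS-oxy)chroman-3-yl]phenol | COc1ccc([C@@H]2COc3cc(O[Si](C(C)C)(C(C)C)C(C)C)ccc3C2)c(O)c1 | intermediate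
8 | 4-bromo-5-methoxy-2-[(3R)-7-(TIPS-oxy)chroman-3-yl]phenol | COc1cc(O)c([C@@H]2COc3cc(O[Si](C(C)C)(C(C)C)C(C)C)ccc3C2)cc1Br | intermediate
9 | (3R)-3-[5-bromo-4-methoxy-2-(TIPS-oxy)phenyl]-7-(TIPS-oxy)chromane | COc1cc(O[Si](C(C)C)(C(C)C)C(C)C)c([C@@H]2COc3cc(O[Si](C(C)C)(C(C)C)C(C)C)ccc3C2)cc1Br | intermediate
10 | 2,4-dihydroxybenzaldehyde | O=Cc1ccc(O)cc1O | starting material
11 | 2-hydroxy-4-(TIPS-oxy)benzaldehyde | O=Cc1ccc(O[Si](C(C)C)(C(C)C)C(C)C)cc1O | intermediate
12 | 2-(2-bromo-4,5-dimethoxyphenyl)acetic acid | COc1cc(Br)c(CC(=O)O)cc1OC | starting material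
13 | 2-(2-hydroxy-4,5-dimethoxyphenyl)acetic acid | COc1cc(O)c(CC(=O)O)cc1OC | intermediate
14 | disodium salt of 2-(2-hydroxy-4,5-dimethoxyphenyl)acetic acid (not isolated) | COc1cc([O-])c(CC(=O)[O-])cc1OC.[Na+].[Na+] | intermediate
15 | 2-[4,5-dimethoxy-2-(TIPS-oxy)phenyl]acetic acid | COc1cc(O[Si](C(C)C)(C(C)C)C(C)C)c(CC(=O)O)cc1OC | intermediate
16 | aryllithium ArF–Li (not isolated) | COc1cc(O[Si](C(C)C)(C(C)C)C(C)C)c([C@@H]2COc3cc(O[Si](C(C)C)(C(C)C)C(C)C)ccc3C2)cc1[Li] | intermediate
17 | sodium 2-formyl-5-(TIPS-oxy)phenoxide (not isolated) | O=Cc1ccc(O[Si](C(C)C)(C(C)C)C(C)C)cc1[O-].[Na+] | intermediate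
18 | 2-[ArF(hydroxy)methyl]-5-(TIPS-oxy)phenol, both carbinol epimers | COc1cc(O[Si](C(C)C)(C(C)C)C(C)C)c([C@@H]2COc3cc(O[Si](C(C)C)(C(C)C)C(C)C)ccc3C2)cc1C(O)c1ccc(O[Si](C(C)C)(C(C)C)C(C)C)cc1O | intermediate
19 | 2-(ArF-methyl)-5-(TIPS-oxy)phenol | COc1cc(O[Si](C(C)C)(C(C)C)C(C)C)c([C@@H]2COc3cc(O[Si](C(C)C)(C(C)C)C(C)C)ccc3C2)cc1Cc1ccc(O[Si](C(C)C)(C(C)C)C(C)C)cc1O | intermediate
20 | 2-(ArF-methyl)-5-(TIPS-oxy)phenyl 2-[4,5-dimethoxy-2-(TIPS-oxy)phenyl]acetate | COc1cc(O[Si](C(C)C)(C(C)C)C(C)C)c(CC(=O)Oc2cc(O[Si](C(C)C)(C(C)C)C(C)C)ccc2Cc2cc([C@@H]3COc4cc(O[Si](C(C)C)(C(C)C)C(C)C)ccc4C3)c(O[Si](C(C)C)(C(C)C)C(C)C)cc2OC)cc1OC | intermediate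
21 | 2-(ArF-methyl)-5-(TIPS-oxy)phenyl 2-diazo-2-[4,5-dimethoxy-2-(TIPS-oxy)phenyl]acetate | COc1cc(O[Si](C(C)C)(C(C)C)C(C)C)c(C(=[N+]=[N-])C(=O)Oc2cc(O[Si](C(C)C)(C(C)C)C(C)C)ccc2Cc2cc([C@@H]3COc4cc(O[Si](C(C)C)(C(C)C)C(C)C)ccc4C3)c(O[Si](C(C)C)(C(C)C)C(C)C)cc2OC)cc1OC | intermediate
22 | (4S)-4-ArF-3-[4,5-dimethoxy-2-(TIPS-oxy)phenyl]-7-(TIPS-oxy)chroman-2-one, mixture of C3 epimers (not isolated) | COc1cc(O[Si](C(C)C)(C(C)C)C(C)C)c(C2C(=O)Oc3cc(O[Si](C(C)C)(C(C)C)C(C)C)ccc3[C@H]2c2cc([C@@H]3COc4cc(O[Si](C(C)C)(C(C)C)C(C)C)ccc4C3)c(O[Si](C(C)C)(C(C)C)C(C)C)cc2OC)cc1OC | intermediate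
23 | (3R,4S)-4-ArF-3-[4,5-dimethoxy-2-(TIPS-oxy)phenyl]-7-(TIPS-oxy)chroman-2-one (trans) | COc1cc(O[Si](C(C)C)(C(C)C)C(C)C)c([C@@H]2C(=O)Oc3cc(O[Si](C(C)C)(C(C)C)C(C)C)ccc3[C@H]2c2cc([C@@H]3COc4cc(O[Si](C(C)C)(C(C)C)C(C)C)ccc4C3)c(O[Si](C(C)C)(C(C)C)C(C)C)cc2OC)cc1OC | intermediate
24 | (2R,3S)-3-ArF-2-[4,5-dimethoxy-2-(TIPS-oxy)phenyl]-3-[2-hydroxy-4-(TIPS-oxy)phenyl]propan-1-ol | COc1cc(O[Si](C(C)C)(C(C)C)C(C)C)c([C@H](CO)[C@@H](c2ccc(O[Si](C(C)C)(C(C)C)C(C)C)cc2O)c2cc([C@@H]3COc4cc(O[Si](C(C)C)(C(C)C)C(C)C)ccc4C3)c(O[Si](C(C)C)(C(C)C)C(C)C)cc2OC)cc1OC | intermediate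
25 | (3R,4S)-4-ArF-3-[4,5-dimethoxy-2-(TIPS-oxy)phenyl]-7-(TIPS-oxy)chromane | COc1cc(O[Si](C(C)C)(C(C)C)C(C)C)c([C@@H]2COc3cc(O[Si](C(C)C)(C(C)C)C(C)C)ccc3[C@H]2c2cc([C@@H]3COc4cc(O[Si](C(C)C)(C(C)C)C(C)C)ccc4C3)c(O[Si](C(C)C)(C(C)C)C(C)C)cc2OC)cc1OC | intermediate
26 | (3R,4S)-4-{4-hydroxy-5-[(3R)-7-hydroxychroman-3-yl]-2-methoxyphenyl}-3-(2-hydroxy-4,5-dimethoxyphenyl)chroman-7-ol | COc1cc(O)c([C@@H]2COc3cc(O)ccc3[C@H]2c2cc([C@@H]3COc4cc(O)ccc4C3)c(O)cc2OC)cc1OC | target

**Step count and risks**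

Total step count: 18. Longest linear sequence: 14 steps (steps 1, 3 to 7 and 11 to 18).

Steps most likely to fail:

Step 15 (Proposed new method). The carbene may be diverted (dimerisation, attack on C8 of ring A or on the other electron-rich arenes), or the catalyst may distinguish the two C4 hydrogens poorly. The fallback uses known chemistry and sets out from benzhydrol 18 and acid 15. p-Toluenesulfinic acid (CH2Cl2, rt) converts 18 into 2-[ArF(p-tolylsulfonyl)methyl]-5-(TIPS-oxy)phenol F1. Cs2CO3 then releases the o-quinone methide F2 in the presence of the mixed pivalic anhydride F3 of acid 15 (t-BuCOCl, i-Pr2NEt) and the chiral isothiourea HBTM-2.1 (10 mol%, CH2Cl2). The C1-ammonium enolate adds to the methide carbon and the ring A phenoxide lactonises, a known formal [4+2] route to cis-3,4-diaryl-3,4-dihydrocoumarins with catalyst control at C4. This returns to the route at mixture 22, which DBU equilibrates to 23 as in step 15.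

Step 6. Positional selectivity of the bromination may be lost (attack at C3' or on ring D) or a second bromine may enter. The fallback sets out from ketone 5, in which ring D is deactivated by the conjugated chromanone carbonyl so that only ring F is activated. NBS (MeCN, 0 °C) should give rac-3-[2-(benzyloxy)-5-bromo-4-methoxyphenyl]-7-(TIPS-oxy)chroman-4-one F4. The transfer hydrogenation of step 4 then gives the cis-(3R,4R) bromo alcohol F5. Ionic deoxygenation (Et3SiH, BF3·OEt2, CH2Cl2, −78 °C) gives (3R)-3-[2-(benzyloxy)-5-bromo-4-methoxyphenyl]-7-(TIPS-oxy)chromane F6, and debenzylation with BCl3 and pentamethylbenzene (CH2Cl2, −78 °C) returns to the route at 8.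

Step 3. The base may open the pyranone ring by retro-oxa-Michael elimination, the ortho-substituted bromide may couple slowly, or a second arylation may occur. The fallback builds the same skeleton through the isoflavone and sets out from 2 and 4. Ketone 2 with pyridinium tribromide (2 equiv) gives 3,3-dibromo-7-(TIPS-oxy)chroman-4-one F7 (not isolated), which Et3N dehydrobrominates to 3-bromo-7-(TIPS-oxy)-4H-chromen-4-one F8. Bromide 4 is converted (n-BuLi, B(OiPr)3, then aqueous acid) into [2-(benzyloxy)-4-methoxyphenyl]boronic acid F9. Suzuki–Miyaura coupling of F8 and F9 (Pd(PPh3)4, K3PO4, dioxane/H2O, 80 °C) gives 3-[2-(benzyloxy)-4-methoxyphenyl]-7-(TIPS-oxy)-4H-chromen-4-one F10. Conjugate reduction with LiBH(s-Bu)3 (THF, −78 °C) returns to the route at 5.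

**Further compounds**

F1 | step 15 | 2-[ArF(p-tolylsulfonyl)methyl]-5-(TIPS-oxy)phenol | Cc1ccc(cc1)S(=O)(=O)C(c1ccc(O[Si](C(C)C)(C(C)C)C(C)C)cc1O)c1cc([C@@H]2COc3cc(O[Si](C(C)C)(C(C)C)C(C)C)ccc3C2)c(O[Si](C(C)C)(C(C)C)C(C)C)cc1OC
F2 | step 15 | 6-(ArF-methylidene)-3-(TIPS-oxy)cyclohexa-2,4-dien-1-one (o-quinone methide, not isolated) | COc1cc(O[Si](C(C)C)(C(C)C)C(C)C)c([C@@H]2COc3cc(O[Si](C(C)C)(C(C)C)C(C)C)ccc3C2)cc1C=C1C=CC(O[Si](C(C)C)(C(C)C)C(C)C)=CC1=O
F3 | step 15 | 2-[4,5-dimethoxy-2-(TIPS-oxy)phenyl]acetic pivalic anhydride (not isolated) | COc1cc(O[Si](C(C)C)(C(C)C)C(C)C)c(CC(=O)OC(=O)C(C)(C)C)cc1OC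
F4 | step 6 | rac-3-[2-(benzyloxy)-5-bromo-4-methoxyphenyl]-7-(TIPS-oxy)chroman-4-one | COc1cc(OCc2ccccc2)c(C2COc3cc(O[Si](C(C)C)(C(C)C)C(C)C)ccc3C2=O)cc1Br
F5 | step 6 | (3R,4R)-3-[2-(benzyloxy)-5-bromo-4-methoxyphenyl]-7-(TIPS-oxy)chroman-4-ol | COc1cc(OCc2ccccc2)c([C@@H]2COc3cc(O[Si](C(C)C)(C(C)C)C(C)C)ccc3[C@@H]2O)cc1Br
F6 | step 6 | (3R)-3-[2-(benzyloxy)-5-bromo-4-methoxyphenyl]-7-(TIPS-oxy)chromane | COc1cc(OCc2ccccc2)c([C@@H]2COc3cc(O[Si](C(C)C)(C(C)C)C(C)C)ccc3C2)cc1Br
F7 | step 3 | 3,3-dibromo-7-(TIPS-oxy)chroman-4-one (not isolated) | O=C1c2ccc(O[Si](C(C)C)(C(C)C)C(C)C)cc2OCC1(Br)Br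
F8 | step 3 | 3-bromo-7-(TIPS-oxy)-4H-chromen-4-one | O=c1c(Br)coc2cc(O[Si](C(C)C)(C(C)C)C(C)C)ccc12
F9 | step 3 | [2-(benzyloxy)-4-methoxyphenyl]boronic acid | COc1ccc(B(O)O)c(OCc2ccccc2)c1
F10 | step 3 | 3-[2-(benzyloxy)-4-methoxyphenyl]-7-(TIPS-oxy)-4H-chromen-4-one | COc1ccc(-c2coc3cc(O[Si](C(C)C)(C(C)C)C(C)C)ccc3c2=O)c(OCc2ccccc2)c1
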